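## Analysis of the target

The target is a 1,4-benzoquinone: C1 and C4 are the carbonyl carbons, C2 carries a methoxy group, C6 carries the side chain, and C3 and C5 are unsubstituted. The side chain is an unbranched fifteen-carbon chain, with C1' a methylene on C6, C2' bearing the acetoxy group, and C3' to C15' forming a tridecyl tail. C2' is the only stereocentre and is (R) (O > C1' > C3' > H), so only absolute configuration has to be set, at a carbon flanked by two methylene groups of almost the same size. That similarity is the first difficulty, because it makes enantioface discrimination of the corresponding C2' ketone by a reducing agent unreliable. The second difficulty is the ring: the methoxyquinone is an electrophile and an oxidant that tolerates neither organometallic reagents nor strong base, and the C1 carbonyl must sit exactly between the methoxy group and the chain. The secondary acetate is base-labile and could shift to a neighbouring free phenol oxygen, so the ester is introduced late and the quinone is released last. The plan rests on C1' being a lone sp3 methylene between ring carbon C6 and the oxygen-bearing C2'. An aryl–boron bond at C6 can therefore be extended by one carbon (C1') and then by a second, stereodefined carbon (C2' with its tail) through two 1,2-shifts on the same boron atom, which ends on C2' exactly where the oxygen is needed.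

## Retrosynthetic reasoning

The quinone is taken off first. Target 18 is traced to phenol 17 by removing the C4 oxygen and returning the C1 carbonyl to a phenolic hydroxyl. In 17 the hydroxyl on C1 is flanked by the methoxy group at C2 and the chain at C6, so only the para carbon C4 is open and the substitution pattern of the quinone is guaranteed. The forward reaction has to be a para-selective phenol-to-quinone oxidation in a near-neutral medium that spares the acetate.

The phenol of 17 is carried as a benzyl ether (16), and the acetate of 16 is traced to carbinol 15 by cutting the acyl C–O bond. Acetylation is placed before debenzylation so that only one hydroxyl is free when the acyl group goes on. The benzyl ether is chosen because it survives organolithium reagents and alkaline oxidation and falls off under neutral reductive conditions that touch neither the ester nor C2'.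

The C2'–O bond of 15 is traced to the C2'–B bond of boronate 14. Oxidative exchange of boron for oxygen goes with retention, so the stereochemical problem moves from a carbinol to a secondary boronate, for which reagent-controlled construction is available.

Both carbon–carbon bonds at C1' are then cut in 14, namely C6–C1' and C1'–C2'. This leaves aryl boronate 4, the one-carbon unit 8 (C1') and carbamate 7 (C2' to C15'). Cutting only C1'–C2' (a benzyl nucleophile plus an aldehyde) would create the stereocentre without control, and cutting C2'–C3' would demand a chiral electrophile. Cutting on both sides of C1' lets boron start on C6 and travel down the chain. In the forward sense, the carbenoid 9 made from 8 inserts once to give benzylic boronate 11, and the enantioenriched lithiated carbamate 12 then inserts to give 14. Each insertion must occur once only, and the second must be stereospecific.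

The C6–B bond of 4 is traced to the C–Br bond of 2 and the diboron reagent 3, and 2 is the O-benzyl derivative of 1. In 1 the bromine already sits ortho to the hydroxyl and meta to the methoxy group, exactly where the chain must go, so the ring regiochemistry is bought and not made.

Carbamate 7 is cut at its O–C(=O) bond to alcohol 5 and carbamoyl chloride 6. C1 of 5 becomes C2', and the hindered carbamate serves first as the directing group for lithiation and then as the leaving group in the 1,2-shift.

## Alternatives that were turned down

Alternative 1: The C2'–O bond is made by asymmetric allylic etherification, and the phenol oxygen is tied temporarily into a five-membered ring. The precursor is the allylic carbonate A1, methyl (2E)-4-(2-hydroxy-3,5-dimethoxyphenyl)but-2-en-1-yl carbonate. Zerovalent palladium (Pd2(dba)3) with a C2-symmetric bis(2-diphenylphosphinobenzamide) ligand of trans-1,2-diaminocyclohexane ionizes the carbonate. The phenol oxygen then attacks the internal allyl terminus and closes the dihydrofuran, giving A2, (2S)-2-ethenyl-5,7-dimethoxy-2,3-dihydro-1-benzofuran. The tail would be attached by cross-metathesis of the vinyl group with tridec-1-ene A3 and saturation of the new alkene. Oxidation with (NH4)2[Ce(NO3)6] would then cleave the aryl–oxygen bond, releasing the C2' hydroxyl and the quinone together, and acetylation would finish the synthesis.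
- For it: the chiral information is used catalytically, which is stronger than the full equivalent of chiral diamine in the chosen route. No protecting group is needed. Both quinone oxygens are already on the ring, so the final oxidation needs no positional selectivity.
- Against it: the configuration depends on catalyst discrimination between rapidly interconverting allyl faces in a short-tethered closure. A2 is itself an allylic aryl ether that the same catalyst can re-ionize. C2' stays allylic until the alkene is reduced, so hydrogenation competes with C–O hydrogenolysis. The cerium oxidation must break the ring C–O bond specifically, with ortho-quinone formation from the adjacent methoxy group as a competitor.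
- Comparison: the step count is about the same (eight to nine). The chosen route gives up catalytic use of the chiral source. In return the configuration is predictable from the reagent and transmitted by stereospecific steps, and the stereocentre is never allylic.

Alternative 2: The quinone ring itself is disconnected. The alkenyllithium from bromide A5, (4R)-2-bromo-4-(tert-butyldimethylsilyloxy)heptadec-1-ene, adds to the ketone carbonyl of A4, 3-methoxycyclobut-3-ene-1,2-dione, to give cyclobutenone A6, 4-hydroxy-3-methoxy-4-[(4R)-4-(tert-butyldimethylsilyloxy)heptadec-1-en-2-yl]cyclobut-2-en-1-one. Heating A6 in toluene opens the four-membered ring to a dienylketene, which closes by six-electron electrocyclization (forming C4–C5) and tautomerizes to hydroquinone A7, 2-methoxy-6-[(2R)-2-(tert-butyldimethylsilyloxy)pentadecyl]benzene-1,4-diol. Oxidation (air or Ag2O), desilylation and acetylation would follow.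
- For it: the route is convergent, and the positions of methoxy, chain and both oxygens follow from the connectivity of A6. Oxidizing a hydroquinone is easier than oxidizing a phenol at its para position, so on the final oxidation this alternative is stronger.
- Against it: the key step does nothing for C2'. The stereocentre must be made separately in A5, carried as a silyl ether, and exchanged for the acetate on the sensitive quinone. A4 is not an article of commerce in quantity and needs two steps from a squarate diester. The count comes to about ten steps.
- Comparison: the chosen route buys the arene and spends its key step on the only real problem, the stereocentre, forming two C–C bonds in the same operation.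

Alternative 3: The benzene ring is built by a polyketide-type aldol condensation. Heating the diketo-dioxinone A8, 6-[(6R)-6-(tert-butyldimethylsilyloxy)-2,4-dioxononadecyl]-2,2-dimethyl-4H-1,3-dioxin-4-one, with methanol releases the trioxo ester A9, methyl (9R)-9-(tert-butyldimethylsilyloxy)-3,5,7-trioxodocosanoate. Its C2 methylene adds to the C7 ketone (Cs2CO3, then HCl), forming ring bond C1–C6 and, after dehydration, resorcylate A10, methyl 2,4-dihydroxy-6-[(2R)-2-(tert-butyldimethylsilyloxy)pentadecyl]benzoate.
- For it: the ring forms under mild conditions with the chain position fixed by the polyketide logic. The stereocentre can come from a catalytic asymmetric hydrogenation of a β-keto ester, again more economical in chirality than the chosen route.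
- Against it: the ring that results has the wrong oxidation pattern. The ester carbon sits on the future C1 and must be excised and replaced by oxygen. The two phenols must be differentiated so that only the chelated one is methylated. The β-silyloxy ketone in A9 can lose silanolate by E1cB elimination under the carbonate base, which would destroy C2'. With starter synthesis, chain assembly and the corrections after the key step, the route exceeds twelve steps.
- Comparison: this alternative constructs a benzene ring that can be purchased with the correct substituents, so the chosen route is shorter and avoids putting the stereocentre at risk next to a ketone.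

Key step: step 4

## Route

Remark on the chemistry: the two homologations of step 4 are run as one telescoped operation with a change of solvent from THF to Et2O between them, because THF would displace the chiral diamine from lithium; the benzylic boronate is not purified.

Step 1
Reactants: 1 2-bromo-6-methoxyphenol
Product: 2 2-(benzyloxy)-1-bromo-3-methoxybenzene
Conditions: BnBr, K2CO3, DMF, rt
Reagents that add atoms: benzyl bromide, BrCc1ccccc1
Why: Williamson ether synthesis (SN2 of the phenoxide on a benzylic bromide); the benzyl ether withstands the organolithium reagents and the alkaline oxidation that follow and is removed later under neutral conditions.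

Step 2
Reactants: 2 2-(benzyloxy)-1-bromo-3-methoxybenzene; 3 bis(pinacolato)diboron
Product: 4 2-[2-(benzyloxy)-3-methoxyphenyl]-4,4,5,5-tetramethyl-1,3,2-dioxaborolane
Conditions: Pd(dppf)Cl2 (cat.), KOAc, 1,4-dioxane, 90 °C
Reagents that add atoms: none
Why: Miyaura borylation: oxidative addition of the aryl bromide to zerovalent palladium, acetate-assisted transmetalation with 3 and reductive elimination; KOAc is too weak a base to drive Suzuki coupling of 4 with unreacted 2.

Step 3
Reactants: 5 1-tetradecanol; 6 N,N-diisopropylcarbamoyl chloride
Product: 7 tetradecyl N,N-diisopropylcarbamate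
Conditions: Et3N, CH2Cl2, reflux
Reagents that add atoms: none
Why: Carbamoylation of a primary alcohol by nucleophilic acyl substitution; the hindered carbamate resists attack at its carbonyl and later directs α-lithiation and serves as the leaving group.

Step 4
Reactants: 4 2-[2-(benzyloxy)-3-methoxyphenyl]-4,4,5,5-tetramethyl-1,3,2-dioxaborolane; 8 bromochloromethane; 7 tetradecyl N,N-diisopropylcarbamate
Product: 14 2-{(2R)-1-[2-(benzyloxy)-3-methoxyphenyl]pentadecan-2-yl}-4,4,5,5-tetramethyl-1,3,2-dioxaborolane, via chloromethyllithium 9 (not isolated), via chloromethyl borate complex 10 (not isolated), via benzylic pinacol boronate 11 (not isolated), via lithiated carbamate 12 (not isolated), via carbamoyloxyalkyl borate complex 13 (not isolated)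
Conditions: BrCH2Cl, n-BuLi, THF, −78 °C to rt; evaporate, Et2O; add to 7 (1.4 equiv), s-BuLi, (−)-sparteine, Et2O, −78 °C; MgBr2·OEt2, reflux
Reagents that add atoms: none
Why: This is the known iterative homologation of boronic esters, two Matteson-type 1,2-metallate rearrangements on one boron atom. Bromine–lithium exchange on 8 in the presence of 4 gives carbenoid 9, which is captured at once by boron as borate 10; on warming, the electron-rich aryl group shifts from boron to carbon with loss of chloride and forms C6–C1' in 11. After the change to Et2O, s-BuLi bound to (−)-sparteine removes the pro-S hydrogen of 7, and the configurationally stable carbenoid 12 adds to the boron of 11 with retention at carbon to give borate 13. When 13 is warmed with MgBr2·OEt2, the benzylic carbon C1' migrates antiperiplanar to the departing carbamate with inversion at C2', which forms C1'–C2' and delivers the (R) boronate 14. No ring is closed. The one new stereocentre is set by the reagent, the chiral diamine deciding which hydrogen of 7 is removed, and is passed on by two stereospecific events, so the near-identical size of C1' and C3' plays no part. The step needs single insertion in the first stage, which is secured because 9 is trapped or decays at −78 °C before the thermally triggered shift creates any 11, and clean capture in the second stage, which is secured by removing residual 8 and THF before the transfer and by using 12 in slight excess over 11.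

Step 5
Reactants: 14 2-{(2R)-1-[2-(benzyloxy)-3-methoxyphenyl]pentadecan-2-yl}-4,4,5,5-tetramethyl-1,3,2-dioxaborolane
Product: 15 (2R)-1-[2-(benzyloxy)-3-methoxyphenyl]pentadecan-2-ol
Conditions: H2O2 (30% aq.), NaOH (2 M aq.), THF, 0 °C to rt
Reagents that add atoms: hydrogen peroxide, OO
Why: Oxidation of a carbon–boron bond by alkaline hydrogen peroxide: hydroperoxide adds to boron and C2' migrates from boron to oxygen with retention, so the (R) boronate should give the (R) carbinol; the aryl ethers are inert.

Step 6
Reactants: 15 (2R)-1-[2-(benzyloxy)-3-methoxyphenyl]pentadecan-2-ol
Product: 16 (2R)-1-[2-(benzyloxy)-3-methoxyphenyl]pentadecan-2-yl acetate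
Conditions: Ac2O, pyridine, DMAP (cat.), CH2Cl2, rt
Reagents that add atoms: acetic anhydride, CC(=O)OC(C)=O
Why: Nucleophile-catalysed O-acylation of a secondary alcohol; the C2'–O bond is not broken, so the configuration is kept, and the phenol is still masked, so only one acetate is introduced.

Step 7
Reactants: 16 (2R)-1-[2-(benzyloxy)-3-methoxyphenyl]pentadecan-2-yl acetate
Product: 17 (2R)-1-(2-hydroxy-3-methoxyphenyl)pentadecan-2-yl acetate
Conditions: H2 (1 atm), Pd/C, EtOAc, rt
Reagents that add atoms: none
Why: Heterogeneous hydrogenolysis of a benzyl aryl ether; C1' carries no heteroatom and the acetate on C2' is homobenzylic, so neither is cleaved, and under neutral conditions the acetyl group should stay on the secondary oxygen and not move to the new phenol.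

Step 8
Reactants: 17 (2R)-1-(2-hydroxy-3-methoxyphenyl)pentadecan-2-yl acetate
Product: 18 (2R)-1-(5-methoxy-3,6-dioxocyclohexa-1,4-dien-1-yl)pentadecan-2-yl acetate
Conditions: K2[ON(SO3)2], KH2PO4 (aq.), acetone/H2O, 0 °C to rt
Reagents that add atoms: dipotassium nitrosodisulfonate K2[ON(SO3)2], [K+].[K+].[O]N(S(=O)(=O)[O-])S(=O)(=O)[O-]
Why: Teuber oxidation: one nitroxyl radical removes the phenolic hydrogen, a second adds through oxygen to the para carbon C4, and loss of imidodisulfonate gives the 1,4-quinone; both ortho positions (C2 methoxy, C6 chain) are blocked, and the near-neutral buffer should leave the acetate and C2' untouched.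

## Compound list

1 | 2-bromo-6-methoxyphenol | COc1cccc(Br)c1O | starting material
2 | 2-(benzyloxy)-1-bromo-3-methoxybenzene | COc1cccc(Br)c1OCc1ccccc1 | intermediate
3 | bis(pinacolato)diboron | CC1(C)OB(OC1(C)C)B1OC(C)(C)C(C)(C)O1 | starting material
4 | 2-[2-(benzyloxy)-3-methoxyphenyl]-4,4,5,5-tetramethyl-1,3,2-dioxaborolane | COc1cccc(B2OC(C)(C)C(C)(C)O2)c1OCc1ccccc1 | intermediate
5 | 1-tetradecanol | CCCCCCCCCCCCCCO | starting material
6 | N,N-diisopropylcarbamoyl chloride | CC(C)N(C(C)C)C(Cl)=O | starting material
7 | tetradecyl N,N-diisopropylcarbamate | CCCCCCCCCCCCCCOC(=O)N(C(C)C)C(C)C | intermediate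
8 | bromochloromethane | ClCBr | starting material
9 | chloromethyllithium | [Li]CCl | intermediate (not isolated)
10 | lithium [2-(benzyloxy)-3-methoxyphenyl](chloromethyl)(2,3-dimethylbutane-2,3-diolato)borate | [Li+].COc1cccc([B-]2(CCl)OC(C)(C)C(C)(C)O2)c1OCc1ccccc1 | intermediate (not isolated)
11 | 2-{[2-(benzyloxy)-3-methoxyphenyl]methyl}-4,4,5,5-tetramethyl-1,3,2-dioxaborolane | COc1cccc(CB2OC(C)(C)C(C)(C)O2)c1OCc1ccccc1 | intermediate (not isolated)
12 | (1S)-1-lithiotetradecyl N,N-diisopropylcarbamate, held as its (−)-sparteine complex | CCCCCCCCCCCCC[C@H]([Li])OC(=O)N(C(C)C)C(C)C | intermediate (not isolated)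
13 | lithium {(1S)-1-[(diisopropylcarbamoyl)oxy]tetradecyl}{[2-(benzyloxy)-3-methoxyphenyl]methyl}(2,3-dimethylbutane-2,3-diolato)borate | [Li+].CCCCCCCCCCCCC[C@H]([B-]1(Cc2cccc(OC)c2OCc2ccccc2)OC(C)(C)C(C)(C)O1)OC(=O)N(C(C)C)C(C)C | intermediate (not isolated)
14 | 2-{(2R)-1-[2-(benzyloxy)-3-methoxyphenyl]pentadecan-2-yl}-4,4,5,5-tetramethyl-1,3,2-dioxaborolane | CCCCCCCCCCCCC[C@H](Cc1cccc(OC)c1OCc1ccccc1)B1OC(C)(C)C(C)(C)O1 | intermediate
15 | (2R)-1-[2-(benzyloxy)-3-methoxyphenyl]pentadecan-2-ol | CCCCCCCCCCCCC[C@H](Cc1cccc(OC)c1OCc1ccccc1)O | intermediate
16 | (2R)-1-[2-(benzyloxy)-3-methoxyphenyl]pentadecan-2-yl acetate | CCCCCCCCCCCCC[C@H](Cc1cccc(OC)c1OCc1ccccc1)OC(C)=O | intermediate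
17 | (2R)-1-(2-hydroxy-3-methoxyphenyl)pentadecan-2-yl acetate | CCCCCCCCCCCCC[C@H](Cc1cccc(OC)c1O)OC(C)=O | intermediate
18 | (2R)-1-(5-methoxy-3,6-dioxocyclohexa-1,4-dien-1-yl)pentadecan-2-yl acetate | CCCCCCCCCCCCC[C@H](CC1=CC(=O)C=C(OC)C1=O)OC(C)=O | target

## Step count and points of risk

Total step count: 8. Longest linear sequence: 7 steps (steps 1, 2, 4, 5, 6, 7, 8); step 3 is a one-step side branch.

Step 4 (key step). Three things can go wrong. The chloromethyl insertion may be incomplete or may happen twice, which would carry aryl or homobenzylic boronates into the second stage, where they also capture 12. The 1,2-shift from borate 13 may be slow, since a hindered carbamate is a reluctant leaving group, which costs yield. The lithiated carbamate may lose configurational integrity through local warming during the transfer, which would erode the enantiomeric purity of 14.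

The fallback gives up the boron shifts and takes C2' from the chiral pool. It sets out from 2 and returns at 15.
- Bromide 2 is converted with Mg in THF into bromo[2-(benzyloxy)-3-methoxyphenyl]magnesium F1.
- Separately, (R)-epichlorohydrin (ClC[C@H]1CO1) is opened at its ring methylene by dodecylmagnesium bromide (CuI cat., THF, −40 °C) to give (2R)-1-chloropentadecan-2-ol F2.
- F2 is closed with NaOH to (2R)-2-tridecyloxirane F3.
- F1 with CuI (cat.) opens F3 at its terminal carbon; the stereocentre is not touched, and aqueous NH4Cl work-up should give carbinol 15 directly.

Step 2. Slow oxidative addition into the electron-rich, ortho-alkoxy aryl bromide can let protodebromination or biaryl coupling of 4 with 2 compete. The fallback replaces catalysis by a polar organometallic route from 2 to 4. Bromine–lithium exchange on 2 (n-BuLi, THF, −78 °C) gives [2-(benzyloxy)-3-methoxyphenyl]lithium F4, which is quenched with 2-isopropoxy-4,4,5,5-tetramethyl-1,3,2-dioxaborolane (CC(C)OB1OC(C)(C)C(C)(C)O1); loss of isopropoxide from the borate gives 4.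

Step 8. The oxidant lives in water while phenol 17, with its fifteen-carbon chain and acetate, is very lipophilic. The oxidation may therefore be slow and heterogeneous, the radical salt may decompose meanwhile, and the ester may hydrolyse over long reaction times. The fallback changes both the order of events and the oxidant. It sets out from 15 and returns at 18.
- Hydrogenolysis of 15 (H2, Pd/C, EtOAc) gives (2R)-1-(2-hydroxy-3-methoxyphenyl)pentadecan-2-ol F5.
- Aerobic oxidation catalysed by Co(salen) (O2, DMF, rt) in homogeneous solution converts the 2,6-disubstituted phenol into 2-[(2R)-2-hydroxypentadecyl]-6-methoxycyclohexa-2,5-diene-1,4-dione F6. Closure of the free hydroxyl onto the quinone would be a disfavoured 5-endo addition.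
- Acetylation under non-nucleophilic conditions (AcCl, 2,6-lutidine, CH2Cl2, 0 °C) gives 18.

## Further compounds

F1 | step 4 | bromo[2-(benzyloxy)-3-methoxyphenyl]magnesium | COc1cccc([Mg]Br)c1OCc1ccccc1
F2 | step 4 | (2R)-1-chloropentadecan-2-ol | CCCCCCCCCCCCC[C@H](CCl)O
F3 | step 4 | (2R)-2-tridecyloxirane | CCCCCCCCCCCCC[C@@H]1CO1
F4 | step 2 | [2-(benzyloxy)-3-methoxyphenyl]lithium | [Li]c1cccc(OC)c1OCc1ccccc1
F5 | step 8 | (2R)-1-(2-hydroxy-3-methoxyphenyl)pentadecan-2-ol | CCCCCCCCCCCCC[C@H](Cc1cccc(OC)c1O)O
F6 | step 8 | 2-[(2R)-2-hydroxypentadecyl]-6-methoxycyclohexa-2,5-diene-1,4-dione | CCCCCCCCCCCCC[C@H](CC1=CC(=O)C=C(OC)C1=O)O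
A1 | alternative 1 | methyl (2E)-4-(2-hydroxy-3,5-dimethoxyphenyl)but-2-en-1-yl carbonate | COC(=O)OC/C=C/Cc1cc(OC)cc(OC)c1O
A2 | alternative 1 | (2S)-2-ethenyl-5,7-dimethoxy-2,3-dihydro-1-benzofuran | C=C[C@H](C1)Oc2c(OC)cc(OC)cc12
A3 | alternative 1 | tridec-1-ene | C=CCCCCCCCCCCC
A4 | alternative 2 | 3-methoxycyclobut-3-ene-1,2-dione | COC1=CC(=O)C1=O
A5 | alternative 2 | (4R)-2-bromo-4-(tert-butyldimethylsilyloxy)heptadec-1-ene | CCCCCCCCCCCCC[C@H](CC(Br)=C)O[Si](C)(C)C(C)(C)C
A6 | alternative 2 | 4-hydroxy-3-methoxy-4-[(4R)-4-(tert-butyldimethylsilyloxy)heptadec-1-en-2-yl]cyclobut-2-en-1-one | CCCCCCCCCCCCC[C@H](CC(=C)C1(O)C(OC)=CC1=O)O[Si](C)(C)C(C)(C)C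
A7 | alternative 2 | 2-methoxy-6-[(2R)-2-(tert-butyldimethylsilyloxy)pentadecyl]benzene-1,4-diol | CCCCCCCCCCCCC[C@H](Cc1cc(O)cc(OC)c1O)O[Si](C)(C)C(C)(C)C
A8 | alternative 3 | 6-[(6R)-6-(tert-butyldimethylsilyloxy)-2,4-dioxononadecyl]-2,2-dimethyl-4H-1,3-dioxin-4-one | CCCCCCCCCCCCC[C@H](CC(=O)CC(=O)CC1=CC(=O)OC(C)(C)O1)O[Si](C)(C)C(C)(C)C
A9 | alternative 3 | methyl (9R)-9-(tert-butyldimethylsilyloxy)-3,5,7-trioxodocosanoate | CCCCCCCCCCCCC[C@H](CC(=O)CC(=O)CC(=O)CC(=O)OC)O[Si](C)(C)C(C)(C)C
A10 | alternative 3 | methyl 2,4-dihydroxy-6-[(2R)-2-(tert-butyldimethylsilyloxy)pentadecyl]benzoate | CCCCCCCCCCCCC[C@H](Cc1cc(O)cc(O)c1C(=O)OC)O[Si](C)(C)C(C)(C)C
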